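**Retrosynthetic overview**
- Last step: the free resorcinol is released from its bis(benzyl) ether by hydrogenolysis.
- Key disconnection C2–C3: the carbinol carbon, normally a carbonyl-type acceptor, is used as a configurationally defined α-oxy carbanion (Hoppe lithiated ethyl carbamate). It is joined to a primary alkylborane, so two donor carbons (C–Li and C–B) are united by a 1,2-metallate shift; this sets C2 as S.
- The alkylborane comes from a terminal alkene, itself made by coupling 3,5-bis(benzyloxy)benzyl bromide with mono-hydroborated tetradeca-1,13-diene (C17–C16 bond).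
- No ring is formed; the aromatic ring is bought intact.

Assumption: ethyl N,N-diisopropylcarbamate and (+)-sparteine are bought as catalogue reagents, and 9-BBN is used as its commercial THF solution.

**Step 1**
Reactants: 1 tetradeca-1,13-diene; 2 1,3-bis(benzyloxy)-5-(bromomethyl)benzene
Product: 4 1,3-bis(benzyloxy)-5-(pentadec-14-en-1-yl)benzene, via B-(tetradec-13-en-1-yl)-9-BBN 3 (not isolated)
Conditions: 1 (5 equiv), 9-BBN (1.3 equiv), THF, 0 °C→rt; then 2 (1.0 equiv), PdCl2(dppf)·CH2Cl2 (5 mol %), K3PO4·H2O (3 equiv), THF, 50 °C; excess 1 recovered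
Reagents that add atoms: none
Why: 9-BBN adds anti-Markovnikov to one terminal alkene of the excess diene, and the primary alkylborane then undergoes a B-alkyl Suzuki–Miyaura sp3–sp3 coupling with the benzylic bromide (the benzyl–Pd intermediate has no β-hydrogen), leaving the second alkene untouched; no stereocenter is formed.

**Step 2**
Reactants: 4 1,3-bis(benzyloxy)-5-(pentadec-14-en-1-yl)benzene; 5 ethyl N,N-diisopropylcarbamate
Product: 10 (S)-17-[3,5-bis(benzyloxy)phenyl]heptadecan-2-ol, via primary alkylborane 6 (not isolated), via (R)-lithiated carbamate 7 (not isolated), via borate complex 8 (not isolated), via secondary alkylborane 9 (not isolated)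
Conditions: flask A: 4, 9-BBN (1.0 equiv), THF, 0 °C→rt; flask B: 5 (1.4 equiv), sBuLi (1.3 equiv), (+)-sparteine (1.4 equiv), Et2O, −78 °C, 5 h; A into B, −78 °C, 1 h, then →rt, 2 h; then 2 M NaOH, 30% H2O2, 0 °C→rt
Reagents that add atoms: hydrogen peroxide (OO)
Why: Hoppe asymmetric deprotonation followed by lithiation–borylation–oxidation: sBuLi/(+)-sparteine removes the pro-R proton of 5 to give the configurationally stable α-oxy carbanion (R)-7, which captures the alkylborane 6 with retention, the primary alkyl group then migrates anti to the carbamate with inversion (1,2-metallate shift) and oxidation with retention fixes C2 as S.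

**Step 3**
Reactants: 10 (S)-17-[3,5-bis(benzyloxy)phenyl]heptadecan-2-ol
Product: 11 Hansfordiol A
Conditions: H2 (1 atm), 10% Pd/C, EtOAc/MeOH 1:1, rt
Reagents that add atoms: none
Why: Hydrogenolysis of the two aryl benzyl ethers over Pd/C leaves the aliphatic secondary alcohol and its S configuration untouched.

**Compound list**
1 | tetradeca-1,13-diene | C=CCCCCCCCCCCCC=C | starting material
2 | 1,3-bis(benzyloxy)-5-(bromomethyl)benzene | BrCc1cc(OCc2ccccc2)cc(OCc2ccccc2)c1 | starting material
3 | 9-(tetradec-13-en-1-yl)-9-borabicyclo[3.3.1]nonane | C=CCCCCCCCCCCCCB1C2CCCC1CCC2 | intermediate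
4 | 1,3-bis(benzyloxy)-5-(pentadec-14-en-1-yl)benzene | C=CCCCCCCCCCCCCCc1cc(OCc2ccccc2)cc(OCc2ccccc2)c1 | intermediate
5 | ethyl N,N-diisopropylcarbamate | CCOC(=O)N(C(C)C)C(C)C | starting material
6 | 9-{15-[3,5-bis(benzyloxy)phenyl]pentadecyl}-9-borabicyclo[3.3.1]nonane | C1CCC2CCCC1B2CCCCCCCCCCCCCCCc1cc(OCc2ccccc2)cc(OCc2ccccc2)c1 | intermediate
7 | (R)-1-lithioethyl N,N-diisopropylcarbamate (formed as its (+)-sparteine complex) | C[C@@H]([Li])OC(=O)N(C(C)C)C(C)C | intermediate
8 | lithium 9-{15-[3,5-bis(benzyloxy)phenyl]pentadecyl}-9-[(1R)-1-(diisopropylcarbamoyloxy)ethyl]-9-boranuidabicyclo[3.3.1]nonane | [Li+].C[C@@H]([B-]1(CCCCCCCCCCCCCCCc2cc(OCc3ccccc3)cc(OCc3ccccc3)c2)C2CCCC1CCC2)OC(=O)N(C(C)C)C(C)C | intermediate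
9 | 9-{(2S)-17-[3,5-bis(benzyloxy)phenyl]heptadecan-2-yl}-9-borabicyclo[3.3.1]nonane | C[C@H](B1C2CCCC1CCC2)CCCCCCCCCCCCCCCc1cc(OCc2ccccc2)cc(OCc2ccccc2)c1 | intermediate
10 | (S)-17-[3,5-bis(benzyloxy)phenyl]heptadecan-2-ol | C[C@H](O)CCCCCCCCCCCCCCCc1cc(OCc2ccccc2)cc(OCc2ccccc2)c1 | intermediate
11 | Hansfordiol A, 5-[(16S)-16-hydroxyheptadecyl]benzene-1,3-diol | C[C@H](O)CCCCCCCCCCCCCCCc1cc(O)cc(O)c1 | target

**Totals**
Total step count: 3. Longest linear sequence: 3 (1 → 4 → 10 → 11).

**Steps most likely to fail, with fallbacks**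

Step 2 (most at risk). The borate 8 may let a ring B–C bond migrate instead of the primary chain, and the enantiomer ratio is reagent-set (about 97:3 expected from sparteine-mediated deprotonation). The fallback keeps a polarity-reversed union but takes the stereocenter from the chiral pool. It sets out from 4: oxidative cleavage of the alkene (OsO4 cat., NaIO4, 2,6-lutidine, dioxane/H2O) gives 14-[3,5-bis(benzyloxy)phenyl]tetradecanal F4. Propane-1,3-dithiol with BF3·OEt2 converts it into 2-{13-[3,5-bis(benzyloxy)phenyl]tridecyl}-1,3-dithiane F5. Deprotonation (tBuLi, THF/HMPA, −78 °C) gives the acyl-anion equivalent 2-lithio-2-{13-[3,5-bis(benzyloxy)phenyl]tridecyl}-1,3-dithiane F6, which opens (S)-2-methyloxirane at its CH2 to give (S)-1-(2-{13-[3,5-bis(benzyloxy)phenyl]tridecyl}-1,3-dithian-2-yl)propan-2-ol F7. Raney nickel in EtOH at rt removes the sulfur and the sequence comes back to the route at 10; any material that loses benzyl groups here is already 11.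

Step 1. The benzylic bromide may homocouple or hydrolyse faster than it cross-couples, and the mono-hydroboration is statistical. The fallback turns the union into a copper-catalysed Grignard coupling. It sets out from 3: oxidative work-up (NaOH, H2O2) gives tetradec-13-en-1-ol F1, CBr4/PPh3 in CH2Cl2 gives 14-bromotetradec-1-ene F2, and Mg in THF gives tetradec-13-en-1-ylmagnesium bromide F3. This is added to 2 with Li2CuCl4 (3 mol %) in THF at −20 → 0 °C and comes back to the route at 4.

Step 3 (least at risk). Hydrogenolysis could stall on trace catalyst poisons or begin to reduce the electron-rich ring. The fallback sets out from 10 and uses Lewis-acid debenzylation instead (BCl3, pentamethylbenzene as benzyl-cation scavenger, CH2Cl2, −78 °C), arriving directly at 11; it makes no new compound (F0).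

**Further compounds**
F1 | step 1 | tetradec-13-en-1-ol | C=CCCCCCCCCCCCCO
F2 | step 1 | 14-bromotetradec-1-ene | C=CCCCCCCCCCCCCBr
F3 | step 1 | tetradec-13-en-1-ylmagnesium bromide | C=CCCCCCCCCCCCC[Mg]Br
F4 | step 2 | 14-[3,5-bis(benzyloxy)phenyl]tetradecanal | O=CCCCCCCCCCCCCCc1cc(OCc2ccccc2)cc(OCc2ccccc2)c1
F5 | step 2 | 2-{13-[3,5-bis(benzyloxy)phenyl]tridecyl}-1,3-dithiane | C1CSC(CCCCCCCCCCCCCc2cc(OCc3ccccc3)cc(OCc3ccccc3)c2)SC1
F6 | step 2 | 2-lithio-2-{13-[3,5-bis(benzyloxy)phenyl]tridecyl}-1,3-dithiane | [Li]C1(CCCCCCCCCCCCCc2cc(OCc3ccccc3)cc(OCc3ccccc3)c2)SCCCS1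
F7 | step 2 | (S)-1-(2-{13-[3,5-bis(benzyloxy)phenyl]tridecyl}-1,3-dithian-2-yl)propan-2-ol | C[C@H](O)CC1(CCCCCCCCCCCCCc2cc(OCc3ccccc3)cc(OCc3ccccc3)c2)SCCCS1
F0 | step 3 | none | none
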